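**Plan**

- Retrosynthesis: the two aryl–C(=O) bonds of the butyryl groups are cut first. Then, in each ring (C1 butyryl, C2 OH, C3 bridge carbon, C4 OH, C5 Me, C6 OMe), the C3–C4 bond is cut, which unravels each benzene into a 6-alkyl-4-methoxy-3-methyl-2-pyranone. Last, the two bonds between the acyl carbons of a glutaryl unit and the γ-carbons of two 2-methylacetoacetate units are cut.
- Enabling feature: C2–C3–CH2–C3′–C2′ is the five-carbon chain of glutaric acid, and C4–C5(Me)–C6(OMe)–C1 of each ring is the C2–C3–C4–C5 segment of a 4-methoxy-3-methyl-2-pyranone whose C6 is the glutaric acyl carbon. The C-methyl/O-methyl adjacency is therefore fixed before either arene exists.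
- Forward: glutaryl bis-Weinreb amide, two-fold dianion acylation (chain joined), both pyranone rings by lactonisation, O-methylation, both benzene rings in one operation, then both butyryl groups.
- Stereochemistry: the target has no stereogenic element. The two epimerisable centres of the tetraketo diester vanish on lactonisation, and the cis relation of ester and ketone arm needed for ring closure is inherited from the pyranone ring.

Key step: step 5

Remark: pseudoaspidin is achiral, so "single enantiomer" places no demand on the route.

**Route**

Step 1
Reactants: 1 pentanedioyl dichloride (glutaryl dichloride); 2 N,O-dimethylhydroxylamine hydrochloride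
Product: 3 N1,N5-dimethoxy-N1,N5-dimethylpentanediamide
Conditions: 2 (2.2 equiv), Et3N (4.6 equiv), CH2Cl2, 0 °C → rt
Reagents that add atoms: N,O-dimethylhydroxylamine hydrochloride (2), CNOC.Cl
Why: Acyl substitution at both acid chloride carbons by the amine freed with Et3N is the standard Weinreb amide preparation and gives an acyl donor that takes up a carbanion only once per carbonyl.

Step 2
Reactants: 3 N1,N5-dimethoxy-N1,N5-dimethylpentanediamide; 4 ethyl 2-methyl-3-oxobutanoate (ethyl 2-methylacetoacetate, racemic)
Product: 6 diethyl 2,12-dimethyl-3,5,9,11-tetraoxotridecanedioate (mixture of diastereomers and enol tautomers), via the dilithio dianion of ethyl 2-methylacetoacetate 5 (not isolated)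
Conditions: 4 (2.6 equiv), LDA (5.2 equiv), THF, 0 °C; then 3, –78 → 0 °C; cold 1 M HCl
Reagents that add atoms: none
Why: This is a two-fold C-acylation of a β-keto ester dianion at its more nucleophilic terminal carbon, and because the N-methoxy-N-methylamide holds the addition stage until the acid quench, the acidic 3,5-dioxo product cannot protonate unreacted dianion and no second addition occurs.

Step 3
Reactants: 6 diethyl 2,12-dimethyl-3,5,9,11-tetraoxotridecanedioate
Product: 7 6,6′-(propane-1,3-diyl)bis(4-hydroxy-3-methyl-2H-pyran-2-one)
Conditions: DBU (3 equiv), toluene, reflux; then 1 M HCl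
Reagents that add atoms: none
Why: In this base-mediated lactonisation of a 3,5-dioxo ester the C5 enolate oxygen of each half attacks its ethyl ester (6-exo-trig acyl substitution), the conjugated 4-hydroxy-2-pyranone is the thermodynamic sink, and both stereocentres of 6 disappear.

Step 4
Reactants: 7 6,6′-(propane-1,3-diyl)bis(4-hydroxy-3-methyl-2H-pyran-2-one); 8 dimethyl sulfate
Product: 9 6,6′-(propane-1,3-diyl)bis(4-methoxy-3-methyl-2H-pyran-2-one)
Conditions: Me2SO4 (2.5 equiv), K2CO3 (3 equiv), acetone, reflux
Reagents that add atoms: dimethyl sulfate (8), COS(=O)(=O)OC
Why: O-Alkylation of the vinylogous acid with dimethyl sulfate and carbonate is known to favour the 4-methoxy-2-pyranone over the 2-methoxy-4-pyranone, and the 3-methyl group blocks the only carbon that could be methylated instead.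

Step 5
Reactants: 9 6,6′-(propane-1,3-diyl)bis(4-methoxy-3-methyl-2H-pyran-2-one)
Product: 11 2,2′-methylenebis(5-methoxy-4-methylbenzene-1,3-diol) [bis(2,6-dihydroxy-4-methoxy-3-methylphenyl)methane], via ring-opened bis(keto enoate) 10 (not isolated)
Conditions: NaOMe (8 equiv), degassed MeOH, sealed vessel, 160–180 °C, Ar; then aq. HCl to pH 3
Reagents that add atoms: none
Why: Methoxide adds to each lactone carbonyl and opens the pyranone to the methyl (E)-3-methoxy-2-methyl-5-oxo-2-enoate 10, in which ester and ketone-bearing CH2 remain cis as in the ring; proton exchange in methanol then gives the enolate on the linker side of the freed ketone, whose α-carbon (future C3) attacks the ester carbon (future C4), methoxide leaves and the cyclohexenedione enol ether tautomerises to the phenoxide of the resorcinol monomethyl ether. The closest known reaction is the alkoxide-induced recyclisation of 4-methoxy-6-methyl-2-pyranone (triacetic acid lactone methyl ether) to 5-methoxyresorcinol, a Dieckmann-type Claisen condensation of a masked 3,5-dioxo ester, run here at both ends of one chain with a CH2 in place of a CH3 nucleophile. Each benzene ring closes by a 6-(enolendo)-exo-trig C-acylation that forms C3–C4 (and C3′–C4′), and the middle carbon of the glutaric chain is left as the bridge. No stereocentre is formed. The step needs Claisen closure to win over aldol addition of the dienolate carbon of one half to the ketone of the other, over relactonisation and over methanolysis of the ketone: in excess methoxide the freed ketones rest as conjugated dienolates and are poor acceptors, aldol addition and relactonisation are reversible whereas Claisen closure ends in an aromatic phenoxide, and with methoxide in methanol ester exchange and addition–elimination at the methoxy-bearing carbon are degenerate. The place of every substituent is dictated by the pyranone (C-methyl next to O-methyl, free CH from pyranone C5), so the ring-forming event has no regiochemical choice to make.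

Step 6
Reactants: 11 2,2′-methylenebis(5-methoxy-4-methylbenzene-1,3-diol); 12 butanoyl chloride (butyryl chloride)
Product: 13 pseudoaspidin
Conditions: PrCOCl (2.3 equiv), TiCl4 (5 equiv), CH2Cl2–MeNO2, 0 °C → rt; then ice/1 M HCl
Reagents that add atoms: butanoyl chloride (12), CCCC(=O)Cl
Why: In this two-fold Friedel–Crafts acylation each ring offers a single unsubstituted carbon (C1, ortho to a titanium-bound phenoxide and para to the C4 hydroxyl), chelation of the new o-hydroxy ketone to titanium deactivates the ring afterwards, and TiCl4 is too weak a Lewis acid to cleave the neighbouring aryl methyl ether.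

**Compound list**

1 | pentanedioyl dichloride (glutaryl dichloride) | O=C(Cl)CCCC(=O)Cl | starting material
2 | N,O-dimethylhydroxylamine hydrochloride | CNOC.Cl | starting material
3 | N1,N5-dimethoxy-N1,N5-dimethylpentanediamide | CON(C)C(=O)CCCC(=O)N(C)OC | intermediate
4 | ethyl 2-methyl-3-oxobutanoate (racemic) | CCOC(=O)C(C)C(C)=O | starting material
5 | dilithium dienolate (dianion) of ethyl 2-methyl-3-oxobutanoate, formed in the flask | [Li+].[Li+].C=C([O-])C(C)=C([O-])OCC | intermediate
6 | diethyl 2,12-dimethyl-3,5,9,11-tetraoxotridecanedioate (stereoisomer and enol mixture) | CCOC(=O)C(C)C(=O)CC(=O)CCCC(=O)CC(=O)C(C)C(=O)OCC | intermediate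
7 | 6,6′-(propane-1,3-diyl)bis(4-hydroxy-3-methyl-2H-pyran-2-one) | O=C1OC(CCCC2=CC(O)=C(C)C(=O)O2)=CC(O)=C1C | intermediate
8 | dimethyl sulfate | COS(=O)(=O)OC | starting material
9 | 6,6′-(propane-1,3-diyl)bis(4-methoxy-3-methyl-2H-pyran-2-one) | O=C1OC(CCCC2=CC(OC)=C(C)C(=O)O2)=CC(OC)=C1C | intermediate
10 | dimethyl (2E,11E)-3,11-dimethoxy-2,12-dimethyl-5,9-dioxotrideca-2,11-dienedioate (drawn neutral with both rings open; present as sodium enolates, and the two halves may equally react one after the other) | COC(=O)/C(C)=C(OC)\CC(=O)CCCC(=O)C/C(OC)=C(C)\C(=O)OC | intermediate
11 | 2,2′-methylenebis(5-methoxy-4-methylbenzene-1,3-diol) | Cc1c(O)c(Cc2c(O)c(C)c(OC)cc2O)c(O)cc1OC | intermediate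
12 | butanoyl chloride | CCCC(=O)Cl | starting material
13 | pseudoaspidin, 1,1′-[methylenebis(2,4-dihydroxy-6-methoxy-5-methyl-3,1-phenylene)]bis(butan-1-one) (achiral) | CCCC(=O)c1c(O)c(Cc2c(O)c(C)c(OC)c(C(=O)CCC)c2O)c(O)c(C)c1OC | target

**Count**

Total steps: 6. Longest linear sequence: 6 (1 → 3 → 6 → 7 → 9 → 11 → 13); compound 4 enters at step 2.

**Steps most likely to fail**

1. Step 5 (key step). Several processes can divert the material:
 - aldol addition of the doubly activated CH2 of one opened half, as its dienolate, to the ketone of the other half (a six-membered aldol that dehydration would make permanent);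
 - cleavage of the freed ketone by methoxide (retro-Claisen acyl transfer);
 - closure of only one arm;
 - migration of the finished bridge to the open ring position by base-induced quinone-methide exchange at the high temperature.

 The fallback builds one ring per molecule and makes the bridge with formaldehyde; it sets out from 4 and comes back to the route at 13. Dianion 5, made from 4 as in step 2, is acylated with N-methoxy-N-methylacetamide to give ethyl 2-methyl-3,5-dioxohexanoate F1. DBU in hot toluene closes this to 4-hydroxy-3,6-dimethyl-2H-pyran-2-one F2, and dimethyl sulfate with K2CO3 converts it into 4-methoxy-3,6-dimethyl-2H-pyran-2-one F3. With NaOMe in methanol in a sealed vessel F3 frees only one ketone, so the recyclisation is the single-ring case with a methyl nucleophile and should give 5-methoxy-4-methylbenzene-1,3-diol F4. Acylation of F4 with 12 and TiCl4 is expected to give 1-(4,6-dihydroxy-2-methoxy-3-methylphenyl)butan-1-one F5 (acyl para to a hydroxyl) together with the isomer acylated between the two hydroxyls, from which it must be separated. The only free ring carbon of F5 lies between two hydroxyls, and aqueous formaldehyde with dilute NaOH at room temperature should join two molecules there to give 13.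

2. Step 6. The HCl/TiCl4 medium may protonate the bridge-bearing carbons at the ipso position, which leads to scission or relocation of the methylene bridge. Ester formation at the phenols may compete with ring acylation, and the methyl ether next to the new ketone may be lost to the Lewis acid. The fallback is a Houben–Hoesch acylation that sets out from 11 and comes back at 13. Compound 11 is treated with butyronitrile, ZnCl2 and dry HCl in ether at 0 °C, where a nitrilium electrophile cannot esterify phenols and no strongly oxophilic metal halide is present. The product should precipitate as 1,1′-[methylenebis(2,4-dihydroxy-6-methoxy-5-methyl-3,1-phenylene)]bis(butan-1-iminium) dichloride F6, which is filtered off and hydrolysed in hot water to 13.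

3. Step 2. Acylation of the second arm may lag behind the first once the mono-adduct aggregates, or the dianion may act as a base toward the amide (α-deprotonation, or elimination across N–OMe with loss of formaldehyde) instead of adding. The fallback forms the pyranone rings from silyl enol ethers and a malonyl dichloride; it sets out from 3 and comes back at 7, bypassing 6 and step 3. Compound 3 with MeMgBr (Weinreb ketone synthesis) gives heptane-2,6-dione F7. Addition of LDA to F7 and TMSCl at –78 °C (internal quench, terminal enolisation trapped before intramolecular aldol) gives 2,6-bis(trimethylsilyloxy)hepta-1,6-diene F8. Methylmalonyl dichloride (2 equiv) in ether, –78 °C → rt, C-acylates each enol ether terminus and the resulting β-diketone acid chloride lactonises, which should deliver 7 directly.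

**Further compounds**

F1 | step 5 | ethyl 2-methyl-3,5-dioxohexanoate | CCOC(=O)C(C)C(=O)CC(C)=O
F2 | step 5 | 4-hydroxy-3,6-dimethyl-2H-pyran-2-one | CC1=CC(O)=C(C)C(=O)O1
F3 | step 5 | 4-methoxy-3,6-dimethyl-2H-pyran-2-one | COC1=C(C)C(=O)OC(C)=C1
F4 | step 5 | 5-methoxy-4-methylbenzene-1,3-diol | COc1cc(O)cc(O)c1C
F5 | step 5 | 1-(4,6-dihydroxy-2-methoxy-3-methylphenyl)butan-1-one | CCCC(=O)c1c(O)cc(O)c(C)c1OC
F6 | step 6 | 1,1′-[methylenebis(2,4-dihydroxy-6-methoxy-5-methyl-3,1-phenylene)]bis(butan-1-iminium) dichloride | CCCC(=[NH2+])c1c(O)c(Cc2c(O)c(C)c(OC)c(C(=[NH2+])CCC)c2O)c(O)c(C)c1OC.[Cl-].[Cl-]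
F7 | step 2 | heptane-2,6-dione | CC(=O)CCCC(C)=O
F8 | step 2 | 2,6-bis(trimethylsilyloxy)hepta-1,6-diene | C=C(O[Si](C)(C)C)CCCC(=C)O[Si](C)(C)C
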